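**Strategy.** Ring A is taken apart completely. Its carbons C5, C6, C7 and C8 come from a diazoacetyl group and an ynol ether, and they are annulated onto the C4a–C8a edge of a preformed 5-aryl-4-pyranone (ring C). The feature exploited is the ring A sequence C5-OH, C6-prenyl, C7-OMe, C8-H, the signature of a vinylketene–alkoxyalkyne benzannulation, together with the enone-like C4a=C8a bond of the pyranone. One photochemical operation forms four C–C bonds, closes ring A and delivers the unprotected target. The precursors are 2-(diazoacetyl)-5-(2,4,5-trimethoxyphenyl)-4H-pyran-4-one, four steps from kojic acid, and 1-methoxy-5-methylhex-4-en-1-yne, one step from chloroacetaldehyde dimethyl acetal.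

Key step: step 6

Remark: the target is achiral; the sp3 centres in intermediates 14 and 16 form as racemates and vanish on aromatisation. Locants C2–C8a are those of the chromen-4-one system of the target.

**Step 1**
Reactants: 1 kojic acid
Product: 2 6-(hydroxymethyl)-4-oxo-4H-pyran-3-yl trifluoromethanesulfonate
Conditions: PhNTf2 (1.05 equiv), Et3N (1.2 equiv), CH2Cl2, 0 °C to rt
Reagents that add atoms: N-phenylbis(trifluoromethanesulfonimide), O=S(=O)(N(c1ccccc1)S(=O)(=O)C(F)(F)F)C(F)(F)F
Why: Chemoselective O-sulfonylation, because Et3N ionises only the enolic 5-OH (far more acidic than the primary alcohol) and the mild triflyl donor PhNTf2 reacts with that oxyanion and leaves the CH2OH group free.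

**Step 2**
Reactants: 2 6-(hydroxymethyl)-4-oxo-4H-pyran-3-yl trifluoromethanesulfonate; 3 2,4,5-trimethoxyphenylboronic acid
Product: 4 2-(hydroxymethyl)-5-(2,4,5-trimethoxyphenyl)-4H-pyran-4-one
Conditions: Pd(OAc)2 (3 mol %), SPhos (6 mol %), K3PO4 (2 equiv), 3 (1.5 equiv), THF/H2O (10:1), 50 °C
Reagents that add atoms: none
Why: Suzuki–Miyaura coupling, in which the electron-poor enol triflate adds readily to zerovalent palladium and the bulky electron-rich phosphine makes the coupling of the ortho-substituted boronic acid fast enough to outrun triflate hydrolysis and protodeboronation.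

**Step 3**
Reactants: 4 2-(hydroxymethyl)-5-(2,4,5-trimethoxyphenyl)-4H-pyran-4-one
Product: 6 4-oxo-5-(2,4,5-trimethoxyphenyl)-4H-pyran-2-carboxylic acid, via pyranone-2-carbaldehyde 5 (not isolated)
Conditions: TEMPO (0.2 equiv), PhI(OAc)2 (2.2 equiv), MeCN/H2O (1:1), rt
Reagents that add atoms: water, O
Why: Oxoammonium (TEMPO) oxidation with PhI(OAc)2 as terminal oxidant, which takes the primary alcohol to the aldehyde and its hydrate on to the acid under near-neutral conditions that spare the electron-rich trimethoxyarene and the pyranone.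

**Step 4**
Reactants: 6 4-oxo-5-(2,4,5-trimethoxyphenyl)-4H-pyran-2-carboxylic acid
Product: 8 2-(diazoacetyl)-5-(2,4,5-trimethoxyphenyl)-4H-pyran-4-one, via acid chloride 7 (not isolated)
Conditions: (COCl)2 (1.1 equiv), cat. DMF, CH2Cl2, 0 °C to rt, concentrate; then CH2N2 (1.5 equiv), Et3N (1.1 equiv), THF/Et2O, −20 to 0 °C, dark
Reagents that add atoms: diazomethane, C=[N+]=[N-]
Why: Acylation of diazomethane by an acid chloride in the Newman–Beal variant of the first Arndt–Eistert stage, where Et3N takes up the HCl so that only a small excess of diazomethane is present and the diazoketone is not converted into the chloromethyl ketone.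

**Step 5**
Reactants: 9 chloroacetaldehyde dimethyl acetal; 10 prenyl bromide
Product: 12 1-methoxy-5-methylhex-4-en-1-yne, via lithium methoxyacetylide 11 (not isolated)
Conditions: Et2NH/n-BuLi (3.0 equiv LiNEt2), THF, 0 °C; then 10 (0.8 equiv), DMPU, −78 °C to rt; cold work-up, distillation
Reagents that add atoms: none
Why: Two base-induced eliminations (MeOH, then HCl) and deprotonation turn the chloroacetal into the alkoxyacetylide, which is alkylated by SN2 displacement at the primary allylic carbon of prenyl bromide in the cation-solvating co-solvent DMPU.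

**Step 6**
Reactants: 8 2-(diazoacetyl)-5-(2,4,5-trimethoxyphenyl)-4H-pyran-4-one; 12 1-methoxy-5-methylhex-4-en-1-yne
Product: 17 5-hydroxy-7-methoxy-6-(3-methylbut-2-en-1-yl)-3-(2,4,5-trimethoxyphenyl)-4H-chromen-4-one (target), via pyranonylketene 13 (not isolated), via cyclobutenone 14 (not isolated), via dienylketene 15 (not isolated), via 4aH-dienone 16 (not isolated)
Conditions: 12 (3 equiv), degassed ClCH2CH2Cl, hν (365 nm), 20 °C; then 80 °C, dark
Reagents that add atoms: none
Why: Light expels N2 from 8 and the pyranon-2-yl group shifts from the carbonyl carbon to the carbene carbon (Wolff rearrangement, forming C8a–C8) to give ketene 13, a vinylketene because the pyranone C2=C3 bond (C8a=C4a of the target) is conjugated with it. The nucleophilic prenyl-bearing carbon of ynol ether 12 attacks the ketene carbonyl carbon in a polar [2+2] cycloaddition (C5–C6 and C7–C8) to give cyclobutenone 14, which opens by a four-electron electrocyclic reaction (light or heat) to dienylketene 15; a thermal six-electron disrotatory electrocyclisation then forms C4a–C5, and the doubly activated C4a–H of dienone 16 tautomerises to the phenol. The closest known reaction type is the Danheiser benzannulation in its diazoketone form, established for alkenyl, aryl and heteroaryl diazoketones with alkoxy- and siloxyalkynes, with the pyranone edge here playing the part of the alkenyl unit. Ring A, the only ring that persists, is closed by the 6π electrocyclisation of 15 followed by enolisation, while the four-membered ring of 14 is a transient product of the [2+2] step. No stereocentre remains, since the sp3 carbons of 14 and 16 are lost on aromatisation. The step needs regiocontrol, which the oxygen-polarised alkyne supplies (prenyl next to C5-OH, methoxy at C7), a single site of closure, which the pyranone offers because its C2 has only C3 as a carbon neighbour, and chemoselectivity, expected because the ynol ether is far more reactive towards the ketene than the trisubstituted prenyl alkene and because long-wavelength light excites the diazoketone rather than the product, whose 5-OH is held in a hydrogen bond to the C4 carbonyl.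

**Compound list**
1 | kojic acid, 5-hydroxy-2-(hydroxymethyl)-4H-pyran-4-one | OCc1cc(=O)c(O)co1 | starting material
2 | 6-(hydroxymethyl)-4-oxo-4H-pyran-3-yl trifluoromethanesulfonate | OCc1cc(=O)c(OS(=O)(=O)C(F)(F)F)co1 | intermediate
3 | 2,4,5-trimethoxyphenylboronic acid | COc1cc(OC)c(B(O)O)cc1OC | starting material
4 | 2-(hydroxymethyl)-5-(2,4,5-trimethoxyphenyl)-4H-pyran-4-one | COc1cc(OC)c(-c2coc(CO)cc2=O)cc1OC | intermediate
5 | 4-oxo-5-(2,4,5-trimethoxyphenyl)-4H-pyran-2-carbaldehyde | COc1cc(OC)c(-c2coc(C=O)cc2=O)cc1OC | intermediate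
6 | 4-oxo-5-(2,4,5-trimethoxyphenyl)-4H-pyran-2-carboxylic acid | COc1cc(OC)c(-c2coc(C(=O)O)cc2=O)cc1OC | intermediate
7 | 4-oxo-5-(2,4,5-trimethoxyphenyl)-4H-pyran-2-carbonyl chloride | COc1cc(OC)c(-c2coc(C(=O)Cl)cc2=O)cc1OC | intermediate
8 | 2-(diazoacetyl)-5-(2,4,5-trimethoxyphenyl)-4H-pyran-4-one | COc1cc(OC)c(-c2coc(C(=O)C=[N+]=[N-])cc2=O)cc1OC | intermediate
9 | chloroacetaldehyde dimethyl acetal, 2-chloro-1,1-dimethoxyethane | COC(CCl)OC | starting material
10 | prenyl bromide, 1-bromo-3-methylbut-2-ene | CC(C)=CCBr | starting material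
11 | lithium methoxyacetylide | [Li]C#COC | intermediate
12 | 1-methoxy-5-methylhex-4-en-1-yne | COC#CCC=C(C)C | intermediate
13 | 2-(2-oxoethenyl)-5-(2,4,5-trimethoxyphenyl)-4H-pyran-4-one (pyranonylketene) | COc1cc(OC)c(-c2coc(C=C=O)cc2=O)cc1OC | intermediate
14 | 3-methoxy-2-(3-methylbut-2-en-1-yl)-4-[4-oxo-5-(2,4,5-trimethoxyphenyl)-4H-pyran-2-yl]cyclobut-2-en-1-one, racemic | COC1=C(CC=C(C)C)C(=O)C1c1cc(=O)c(-c2cc(OC)c(OC)cc2OC)co1 | intermediate
15 | dienylketene 2-[3-methoxy-5-methyl-2-(oxomethylidene)hexa-1,4-dien... ] described as O=C=C(prenyl)–C(OMe)=CH–(pyranon-2-yl), ketene carbon and pyranone cis across the C(OMe)=CH bond | O=C=C(CC=C(C)C)/C(OC)=C\c1cc(=O)c(-c2cc(OC)c(OC)cc2OC)co1 | intermediate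
16 | 7-methoxy-6-(3-methylbut-2-en-1-yl)-3-(2,4,5-trimethoxyphenyl)-4aH-chromene-4,5-dione, racemic | O=C1C(CC=C(C)C)=C(OC)C=C2OC=C(c3cc(OC)c(OC)cc3OC)C(=O)C12 | intermediate
17 | 5-hydroxy-7-methoxy-6-(3-methylbut-2-en-1-yl)-3-(2,4,5-trimethoxyphenyl)-4H-chromen-4-one | COc1cc(OC)c(-c2coc3cc(OC)c(CC=C(C)C)c(O)c3c2=O)cc1OC | target

**Totals.** Total step count: 6. Longest linear sequence: 5 steps (steps 1, 2, 3, 4 and 6); step 5 is a one-step branch.

**Steps most likely to fail**

1. Step 6. The route carries its risk here, because a 4-pyranone edge has not served before as the alkenyl unit of this benzannulation. What may go wrong: light is absorbed unproductively by the pyranone chromophore, or the photogenerated carbene is diverted before the Wolff shift, so that the ketene never forms cleanly. Fallback (sets out from 8, comes back at 17, entering the cascade at ketene 13): the same ketene is made without light. Silver-promoted Wolff rearrangement of 8 in the dark (PhCO2Ag, Et3N, THF/H2O) should give [4-oxo-5-(2,4,5-trimethoxyphenyl)-4H-pyran-2-yl]acetic acid F1. (COCl)2 with cat. DMF converts it into [4-oxo-5-(2,4,5-trimethoxyphenyl)-4H-pyran-2-yl]acetyl chloride F2. Slow addition of Et3N to F2 and excess 12 in toluene at rt generates 13 by dehydrochlorination and traps it as cyclobutenone 14; heating to 80–110 °C then carries 14 through 15 and 16 to 17. Each stage is known chemistry: Arndt–Eistert homologation, ketene formation from an acid chloride, ketene–alkoxyalkyne [2+2] cycloaddition and thermal rearrangement of a 4-alkenylcyclobutenone to a phenol.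

2. Step 4. What may go wrong: diazomethane adds as a 1,3-dipole across an electron-poor pyranone double bond (pyrazoline formation), or HCl strips N2 from the diazoketone. Fallback (sets out from acid chloride 7, comes back at 8): the diazo group is installed by diazo transfer instead of by acylation of diazomethane. Treating 7 with MeNHOMe·HCl and pyridine in CH2Cl2 should give N-methoxy-N-methyl-4-oxo-5-(2,4,5-trimethoxyphenyl)-4H-pyran-2-carboxamide F3. MeMgBr in THF at −78 °C converts it into 2-acetyl-5-(2,4,5-trimethoxyphenyl)-4H-pyran-4-one F4. Detrifluoroacetylative diazo transfer then follows: LiHMDS and CF3CO2CH2CF3 in THF at −78 °C give 4,4,4-trifluoro-1-[4-oxo-5-(2,4,5-trimethoxyphenyl)-4H-pyran-2-yl]butane-1,3-dione F5, which is not isolated and is treated with MsN3, Et3N and H2O in MeCN to give 8.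

3. Step 5. What may go wrong: the acetylide alkylates slowly or with allylic transposition, residual amide base isomerises the skipped enyne, and the volatile, acid-sensitive methyl ynol ether is lost on isolation. Fallback (sets out from 8, comes back at 17): the C7 oxygen is carried as a silyl ether and the alkyne is made by ester homologation rather than acetylide alkylation. Commercial ethyl 4-methylpent-3-enoate (CCOC(=O)CC=C(C)C) is subjected to Kowalski homologation (CH2Br2/LiTMP, THF, −78 °C; then n-BuLi; ynolate O-silylated with TIPSOTf) to give triisopropyl[(5-methylhex-4-en-1-yn-1-yl)oxy]silane F6. F6 replaces 12 under the conditions of step 6 and with 8 should give 5-hydroxy-6-(3-methylbut-2-en-1-yl)-3-(2,4,5-trimethoxyphenyl)-7-(triisopropylsilyloxy)-4H-chromen-4-one F7. TBAF in THF at 0 °C frees 5,7-dihydroxy-6-(3-methylbut-2-en-1-yl)-3-(2,4,5-trimethoxyphenyl)-4H-chromen-4-one F8. MeI (1.1 equiv) with K2CO3 in acetone methylates only the 7-OH, the 5-OH being chelated to the C4 carbonyl, and gives 17.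

**Further compounds**
F1 | step 6 | [4-oxo-5-(2,4,5-trimethoxyphenyl)-4H-pyran-2-yl]acetic acid | COc1cc(OC)c(-c2coc(CC(=O)O)cc2=O)cc1OC
F2 | step 6 | [4-oxo-5-(2,4,5-trimethoxyphenyl)-4H-pyran-2-yl]acetyl chloride | COc1cc(OC)c(-c2coc(CC(=O)Cl)cc2=O)cc1OC
F3 | step 4 | N-methoxy-N-methyl-4-oxo-5-(2,4,5-trimethoxyphenyl)-4H-pyran-2-carboxamide | COc1cc(OC)c(-c2coc(C(=O)N(C)OC)cc2=O)cc1OC
F4 | step 4 | 2-acetyl-5-(2,4,5-trimethoxyphenyl)-4H-pyran-4-one | COc1cc(OC)c(-c2coc(C(C)=O)cc2=O)cc1OC
F5 | step 4 | 4,4,4-trifluoro-1-[4-oxo-5-(2,4,5-trimethoxyphenyl)-4H-pyran-2-yl]butane-1,3-dione | COc1cc(OC)c(-c2coc(C(=O)CC(=O)C(F)(F)F)cc2=O)cc1OC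
F6 | step 5 | triisopropyl[(5-methylhex-4-en-1-yn-1-yl)oxy]silane | CC(C)=CCC#CO[Si](C(C)C)(C(C)C)C(C)C
F7 | step 5 | 5-hydroxy-6-(3-methylbut-2-en-1-yl)-3-(2,4,5-trimethoxyphenyl)-7-(triisopropylsilyloxy)-4H-chromen-4-one | COc1cc(OC)c(-c2coc3cc(O[Si](C(C)C)(C(C)C)C(C)C)c(CC=C(C)C)c(O)c3c2=O)cc1OC
F8 | step 5 | 5,7-dihydroxy-6-(3-methylbut-2-en-1-yl)-3-(2,4,5-trimethoxyphenyl)-4H-chromen-4-one | COc1cc(OC)c(-c2coc3cc(O)c(CC=C(C)C)c(O)c3c2=O)cc1OC
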